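The data were computed on assumed constants.

The product fraction in these flasks falls short of what the starting material loses, and two chemists read that shortfall differently.

| setting | gamma | alpha | eta | amber | ochre | teal | green | blue | grey |
|---|---|---|---|---|---|---|---|---|---|
| starting material | 1.2 M | 1.9 M | 1.5 M | 1.5 M | 1.0 M | 1.5 M | 2.5 M | 1.0 M | 3.0 M |
| gas phase | 170 mM (held) | 170 mM (held) | 170 mM (held) | 170 mM (held) | 170 mM (held) | 170 mM (held) | 170 mM (held) | 170 mM (held) | 170 mM (held) |
| catalyst | 7.5 mM | 7.5 mM | 12 mM | 4.0 mM | 25 mM | 7.5 mM | 12 mM | 5.0 mM | 7.5 mM |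
| remark | run made earlier | run made earlier | run made earlier |  |  |  |  |  |  |
| time |  |  |  | 4.0 h | 4.0 h | 4.0 h | 4.0 h | 4.0 h | 4.0 h |

| run | time / h | product / % | starting material / % |
|---|---|---|---|
| gamma | 0.333 | 13.8 | 78.9 |
| gamma | 1.00 | 36.0 | 51.2 |
| gamma | 2.00 | 54.4 | 29.2 |
| gamma | 3.00 | 64.1 | 17.8 |
| alpha | 0.250 | 9.6 | 82.3 |
| alpha | 0.500 | 20.1 | 67.9 |
| alpha | 1.33 | 39.8 | 38.4 |
| alpha | 3.00 | 58.5 | 15.4 |
| eta | 0.250 | 16.3 | 78.2 |
| eta | 0.500 | 28.5 | 60.4 |
| eta | 1.33 | 56.7 | 28.7 |
| eta | 3.00 | 74.6 | 9.4 |

(readings scatter by 0.5 percentage points)

* the flasks by amount of product, in percent of the starting material charged, highest first, at 4.0 h (amber / ochre / teal / green / blue / grey)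
* the same order at 25 min (amber / ochre / teal / green / blue / grey)
* the amount of product, in percent of the starting material charged of the flask you put first, at 4.0 h
* the amount of product, in percent of the starting material charged of the flask you put last, at 4.0 h

The first keeps a clock. Product follows a first-order constant k that goes with c(catalyst), so the fraction made is 1 − E, with E = exp(−kt). Teal and grey carry the same catalyst, so on the clock they tie.

The second chemist points at the missing part. At their last readings, both at 3.00 h and with equal catalyst, alpha has lost 26.1% and gamma 18.1%, more in the richer flask. She takes the loss as second order in starting material, so with a fraction a left, product outruns loss by s/a.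

By 1.00 h gamma has made 36.0% and lost 12.8%, while a averaged about 75.6%. So s is 2.13 there. This s, the competition number, is a selectivity factor at the charge: product rate over loss rate at a full flask, scaling as c(catalyst)/c(starting material). The same reading then gives k = 0.500 /h for gamma.

Integrating both losses joins the two views: the product fraction is s·ln(1 + (1 − E)/s). Late, as E shrinks, the formula tends to s·ln(1 + 1/s); for s far above one, it returns the clock.

Ochre has s = 8.51. My reckoning for 4.0 h is ochre 94.4%, green 75.5%, teal 69.9%, blue 61.2%, grey 59.6%, amber 49.3%. At 25 min the ranks hold except that grey, at 17.0%, leads blue, at 12.5%.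

The forecast, holding that “it is an uncatalysed second-order side reaction”, stands on her side with ochre > green > teal > blue > grey > amber and, at 25 min, ochre > green > teal > grey > blue > amber, giving 91% for ochre, lower than my figure, and 49% for amber.

The flasks give ochre > green > teal > blue > grey > amber and, at 25 min, ochre > green > teal > grey > blue > amber, with ochre at 90.1% and amber at 48.4%.

    dissolved gas → decomposed reagent (k = 0.150 /h)
    gas phase ⇌ dissolved gas, rate k2*(csat - [dissolved gas]) (kL = 110 /h)
    2 starting material → homo dimer (k = 0.0980 /M/h)
    starting material + dissolved gas + catalyst ⇌ catalyst + product (K = 140 /M, k = 400 /M²/h)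

Teal at 67.5% and grey at 56.8% part by 11 percentage points, so the clock, which tied them, loses. In ochre the reversible product step relaxes in 0.322 h, short against the 4.0 h of the run. Ochre's 3.85% of starting material stands beside 90.1% of product, a balance the join lacks, while its 6.08% of homo dimer sits by 5.88%, the reciprocal of twice its s. A neighbour of ochre with 6.30 mM of catalyst has s = 2.14, which joins to 69.0%, and it gives 67.1%.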